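## Structural features

The target is a 2-aryl-3-hydroxymethyl-2,3-dihydro-1,4-benzodioxine neolignan: benzene ring A is fused through C4a and C8a to dioxane ring B, numbered O1–C2–C3–O4 with O1 on C8a and O4 on C4a. Ring A carries a methoxy group at C5, next to the O4-bearing C4a, and an (E)-propenal chain at C7, para to C4a. C2 bears ring C, a 3,4-dihydroxy-5-methoxyphenyl group, and the adjacent C3 bears the hydroxymethyl carbon C9; both neighbouring stereocentres are R, which places aryl and hydroxymethyl trans. The fragile groups are the catechol of ring C (oxidation), the enal (conjugate addition, reduction, further olefination) and the C2–O1 bond, a benzylic aryl ether para to an oxygen donor that ionises under protic or Lewis acid. That lability is also useful: C2 can be set late with a bias toward trans, so the real difficulties are the absolute configuration at C3 and the regiochemistry of ring B, that is, which of the two neighbouring ring A oxygens carries C3. The key step exploits that C3 is bonded to exactly O4, C2 and C9, the pattern of a diazoacetate carbene carbon placed between a phenol oxygen (O4 of ring A) and an aldehyde carbon (C2 with ring C), its ester carbon being C9.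

## Logic of the disconnections

13 from 12. The last cut is at the two O–Si bonds on ring C. Catechol and enal are then exposed together only in the final step, by buffered fluoride, which touches neither the enal nor the C2–O1 ether. Benzyl ethers are avoided here because their removal would need hydrogenolysis, which the enal does not survive, or a boron Lewis acid, which threatens the C2–O1 bond. The demand is that the silyl ethers last through acid, hydride, MnO2 and a warm ylide.

12 from 10 and 11. The Cα=Cβ bond of the enal is cut. 11 brings both carbons and the aldehyde in one olefination, so the side chain shrinks to a ring A aldehyde. The forward step must stop after one olefination, give the E alkene and tolerate the free C9 hydroxyl.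

10 from 9 from 8. These are changes of oxidation level only: the C7 aldehyde of 10 comes from the benzylic alcohol of 9, and both alcohols of 9 come from the two esters of 8. Keeping C7 and C9 as esters up to 8 means ring A stays electron-poor and acid-stable during ring closure. The oxidant must distinguish the benzylic from the saturated primary alcohol, and the reduction must not enolise the C3 ester.

8 from 6 (through 7). The O1–C2 bond is cut, which opens ring B to a benzylic alcohol and a masked ring A phenol. C2 becomes a carbinol whose configuration does not matter, because the forward closure passes through a planar benzylic cation and is steered to trans by the C3 substituent. The gain is one ring and one stereochemical requirement fewer. The forward step must ionise a carbon next to an ester-bearing carbon without losing the C3 hydrogen or the silyl ethers.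

6 from 2, 4 and 5. The O4–C3 and C2–C3 bonds are cut together: C3 and C9 become the carbene carbon and ester of 5, O4 the free phenol oxygen of 2, and C2 the carbonyl carbon of 4. The whole skeleton falls to three pieces of low complexity and C3 is set by a catalyst. The MOM ether on O1 of 2 leaves only O4 free, which fixes the regiochemistry of ring B. The forward step must trap the oxonium ylide (enol) with an aldehyde faster than proton shift, and with control of the enol face.

2 from 1, and 4 from 3. One acetal O–C bond and two O–Si bonds are cut, back to purchasable materials. For 2 one of two catechol oxygens has to be singled out; this is done through the dianion, in which the oxygen meta to the ester is the more nucleophilic. For 4 both phenols are silylated, so no selectivity is needed.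

## Other disconnections considered

Alternative 1: The cut is the O1–C2 bond, made by oxidation instead of ionisation. The open-chain ether A1 already has the O4–C3 bond and the silyl-protected C9; C2 is still a CH2 group and ring C has a free 4'-hydroxyl next to a MOM ether. Ag2O would dehydrogenate this para-alkyl phenol to a para-quinone methide, and the ring A hydroxyl O1 would add to its exocyclic carbon C2 to close ring B and give the trans aldehyde A2.
- In favour: oxidation of such phenols to quinone methides and their capture by phenols is established chemistry. C3 would come from the chiral pool and is never at risk. A2 already holds the C7 aldehyde, so its endgame is no longer than that from 10.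
- Against: A1 carries two phenols and an aldehyde, and the oxidant must pick the ring C phenol. Intermolecular capture and tautomerisation of the quinone methide to a styrene compete with the six-membered closure. The trans preference at C2 rests only on 1,2-induction in a kinetic addition. Making A1 needs an ether bond from a doubly ortho-substituted phenol to a secondary carbon and a separate construction of the C2–C3 bond.
- Comparison: on precedent and on the security of C3 the alternative is the better plan. On the need to tell O1 from O4 the two are equal. On convergence and step count the chosen plan is better, and on C2 it is better because its closure runs through a cation that can re-form.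

Alternative 2: The cut is C2–C3. In the ether aldehyde A3, O1 carries the ring C benzyl group and O4 a 2-oxoethyl arm. DDQ would take a hydride from the benzylic CH2 to give an aryloxy-stabilised carbenium ion at C2. The enamine formed from the aldehyde arm and a chiral secondary amine, for example 2-[diphenyl(trimethylsilyloxy)methyl]pyrrolidine used as whichever enantiomer delivers the drawn configuration of the product, would attack it, closing ring B and giving the trans aldehyde A4.
- In favour: A3 needs only two O-alkylations, so the precursor is shorter than anything in the chosen plan, and here the alternative is clearly better on step economy. Both stereocentres would be set by a catalyst in one event.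
- Against: DDQ also oxidises enamines. An aryl benzyl ether is a weaker hydride donor than an alkyl one, and the cation tends to collapse to aldehyde and phenol, which is the usual use of this reagent. A4 is an α-aryloxy aldehyde, open to epimerisation and to β-elimination of the O1 phenoxide, which would destroy both centres.
- Comparison: in mechanistic risk the two plans are equal, as both go beyond known chemistry. The chosen plan is better in that C3 is set in a configurationally stable ester and C2 is corrected later, whereas here both centres must be right kinetically and are then stored in a labile aldehyde.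

Alternative 3: Two bonds are cut, O1–C2 and O4–C4a. Bromophenol A5 would open the cis-epoxide A6 at its benzylic carbon with inversion to give bromo alcohol A7. Pd(OAc)2, a di-tert-butyl(biaryl)phosphine and Cs2CO3 would then join the C3 hydroxyl to C4a, closing ring B with retention at both centres and giving A8.
- In favour: every bond comes from a known reaction class, so on precedent the alternative is better. Both stereocentres derive from one epoxide and no acid equilibration is needed. The endgame from A8 equals that from 8.
- Against: A6 is an acid-sensitive cis-epoxide on an electron-rich arene that must be made enantiopure. Phenolysis at such a benzylic carbon can leak into an SN1 path, and since the palladium step retains configuration, any leak appears as cis product without correction. The aryl bromide lies between two ortho oxygens, and palladium alkoxides of secondary alcohols are prone to β-hydride elimination.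
- Comparison: structure and stereochemical logic are sound and, in principle, more predictable than the chosen plan. The count of steps to A5, A6 and A7 is clearly higher, and the route is less convergent.

Key step: step 3

Assumption: the (R)-configured phosphoric acid is taken to give the 2S configuration of 6; if the induction runs the other way, the (S)-acid is used with no other change.
Remark on names: benzodioxines are named with the ring B numbering used above (aryl on C2, C9 on C3, methoxy on C5, side chain on C7); TBS stands for tert-butyldimethylsilyl.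

## Route

Step 1
Reactants: 1 methyl 3,4-dihydroxy-5-methoxybenzoate
Product: 2 methyl 4-hydroxy-3-methoxy-5-(methoxymethoxy)benzoate
Conditions: NaH (2.1 equiv), DMF, 0 °C, argon; MOMCl (1.0 equiv), −20 → 0 °C; aq. NH4Cl
Reagents that add atoms: chloromethyl methyl ether (MOMCl), COCCl
Why: Regioselective O-alkylation of a catechol dianion: with both phenols deprotonated, the 3-oxide, not conjugated to the para ester and with one ortho neighbour only, is the more nucleophilic site and should take the single equivalent of MOMCl. The remaining 4-oxide is stabilised and flanked on both sides, which holds back a second alkylation.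

Step 2
Reactants: 3 3,4-dihydroxy-5-methoxybenzaldehyde (5-hydroxyvanillin)
Product: 4 3,4-bis(tert-butyldimethylsilyloxy)-5-methoxybenzaldehyde
Conditions: TBSCl (2.5 equiv), imidazole (5 equiv), DMF, rt
Reagents that add atoms: tert-butyldimethylsilyl chloride (TBSCl), CC(C)(C)[Si](C)(C)Cl
Why: Imidazole-promoted silylation of both phenols; no selectivity is required. Silyl ethers are chosen because they are inert to rhodium carbenes, still donate into ring C for the later cationic closure, and leave at the end under buffered fluoride.

Step 3
Reactants: 2 methyl 4-hydroxy-3-methoxy-5-(methoxymethoxy)benzoate; 4 3,4-bis(tert-butyldimethylsilyloxy)-5-methoxybenzaldehyde; 5 ethyl diazoacetate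
Product: 6 ethyl (2S,3R)-3-[3,4-bis(tert-butyldimethylsilyloxy)-5-methoxyphenyl]-3-hydroxy-2-[2-methoxy-4-(methoxycarbonyl)-6-(methoxymethoxy)phenoxy]propanoate
Conditions: Rh2(OAc)4 (2 mol %), (R)-3,3'-bis(2,4,6-triisopropylphenyl)-1,1'-binaphthyl-2,2'-diyl hydrogen phosphate ((R)-TRIP, 10 mol %), 4 Å MS, CH2Cl2, 0 °C; 5 (1.5 equiv) added over 6 h to 2 (1.0 equiv) and 4 (1.5 equiv)
Reagents that add atoms: none
Why: Proposed new method: Rh2(OAc)4 should turn 5 into an electrophilic rhodium carbene, to which the phenol oxygen of 2 adds to give an oxonium ylide in equilibrium with its enol; the closest known reaction type is the Rh2(OAc)4 and chiral Brønsted acid co-catalysed three-component coupling of aryl diazoacetates with alcohols and imines or activated aldehydes by trapping of the oxonium ylide, not yet shown for an acceptor-only diazoacetate with a phenol and an electron-rich benzaldehyde. Before the 1,2-proton shift that would end in plain O–H insertion, the enol should add to aldehyde 4 held by the phosphoric acid, so that the C2–C3 bond follows the O4–C3 bond in the same operation (aldol-type trapping). No ring closes. The stereocentre at the aryloxy carbon (2S in 6, the later C3) is set by the chiral phosphate, which binds the enol O–H with its P=O oxygen and the aldehyde with its P–OH group in one cyclic transition state and so decides which enol face reacts. The carbinol centre forms in the same transition state (3R, the syn adduct, is drawn), but its control is not needed, since step 4 passes through a planar benzylic cation and both epimers converge. The step needs O–H attack to beat carbonyl-ylide and arene pathways, and trapping to beat proton transfer: the first is secured by the acidic phenol O–H of 2, whose other ring A oxygen is blocked as the MOM ether so that only O4 reacts; the second by the bifunctional acid, an excess of 4 at high concentration, low temperature and slow addition of 5, which also limits carbene dimerisation.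

Step 4
Reactants: 6 ethyl (2S,3R)-3-[3,4-bis(tert-butyldimethylsilyloxy)-5-methoxyphenyl]-3-hydroxy-2-[2-methoxy-4-(methoxycarbonyl)-6-(methoxymethoxy)phenoxy]propanoate
Product: 8 ethyl (2R,3S)-2-[3,4-bis(tert-butyldimethylsilyloxy)-5-methoxyphenyl]-5-methoxy-7-(methoxycarbonyl)-2,3-dihydro-1,4-benzodioxine-3-carboxylate, via free ring A phenol 7 (not isolated)
Conditions: TFA (10 equiv), CH2Cl2–(CF3)2CHOH 4:1, 0 °C → rt
Reagents that add atoms: none
Why: Acidolysis of the aryl MOM ether frees the O1 phenol (7); in the ionising, non-nucleophilic fluoro alcohol the benzylic alcohol then gives a cation stabilised by the para silyloxy group, which the neighbouring phenol captures in a six-membered dehydrative etherification. Attack on the planar cation anti to the C3 ester should give the trans (2R) isomer from either carbinol epimer of 6, while C3 is not touched and aryl silyl ethers tolerate anhydrous TFA.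

Step 5
Reactants: 8 ethyl (2R,3S)-2-[3,4-bis(tert-butyldimethylsilyloxy)-5-methoxyphenyl]-5-methoxy-7-(methoxycarbonyl)-2,3-dihydro-1,4-benzodioxine-3-carboxylate
Product: 9 [(2R,3R)-2-[3,4-bis(tert-butyldimethylsilyloxy)-5-methoxyphenyl]-5-methoxy-2,3-dihydro-1,4-benzodioxine-3,7-diyl]dimethanol
Conditions: iBu2AlH (6 equiv), CH2Cl2, −78 → 0 °C; aq. KNaC4H4O6 (potassium sodium tartrate)
Reagents that add atoms: none
Why: Reduction of both esters with a non-basic aluminium hydride, which avoids enolisation of the C3 ester and with it epimerisation or β-elimination of the O1 phenoxide. Aryl silyl ethers survive iBu2AlH at low temperature; the descriptor at C3 changes from S to R only through the change in substituent priority.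

Step 6
Reactants: 9 [(2R,3R)-2-[3,4-bis(tert-butyldimethylsilyloxy)-5-methoxyphenyl]-5-methoxy-2,3-dihydro-1,4-benzodioxine-3,7-diyl]dimethanol
Product: 10 (2R,3R)-2-[3,4-bis(tert-butyldimethylsilyloxy)-5-methoxyphenyl]-3-(hydroxymethyl)-5-methoxy-2,3-dihydro-1,4-benzodioxine-7-carbaldehyde
Conditions: MnO2 (activated, 15 equiv), CH2Cl2, rt
Reagents that add atoms: none
Why: MnO2 oxidation is selective for benzylic alcohols; the saturated primary C9 alcohol, the silyl ethers and the masked catechol are left alone.

Step 7
Reactants: 10 (2R,3R)-2-[3,4-bis(tert-butyldimethylsilyloxy)-5-methoxyphenyl]-3-(hydroxymethyl)-5-methoxy-2,3-dihydro-1,4-benzodioxine-7-carbaldehyde; 11 (triphenylphosphoranylidene)acetaldehyde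
Product: 12 (2E)-3-[(2R,3R)-2-[3,4-bis(tert-butyldimethylsilyloxy)-5-methoxyphenyl]-3-(hydroxymethyl)-5-methoxy-2,3-dihydro-1,4-benzodioxin-7-yl]prop-2-enal
Conditions: 11 (1.3 equiv), toluene, 80 °C
Reagents that add atoms: none
Why: Wittig olefination with a stabilised ylide, which should give the E enal and tolerates the free C9 hydroxyl. A small excess of ylide and monitoring limit a second homologation of the product.

Step 8
Reactants: 12 (2E)-3-[(2R,3R)-2-[3,4-bis(tert-butyldimethylsilyloxy)-5-methoxyphenyl]-3-(hydroxymethyl)-5-methoxy-2,3-dihydro-1,4-benzodioxin-7-yl]prop-2-enal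
Product: 13 (2E)-3-[(2R,3R)-2-(3,4-dihydroxy-5-methoxyphenyl)-3-(hydroxymethyl)-5-methoxy-2,3-dihydro-1,4-benzodioxin-7-yl]prop-2-enal
Conditions: Bu4NF (2.5 equiv), AcOH (3 equiv), THF, 0 °C
Reagents that add atoms: none
Why: Fluoride cleavage of the two aryl silyl ethers. The AcOH buffer keeps the catechol protonated, so that neither air oxidation nor base-induced quinone methide opening of the C2–O1 bond should occur, and the enal is not exposed to a basic nucleophile.

## Compound list

1 | methyl 3,4-dihydroxy-5-methoxybenzoate | COC(=O)c1cc(O)c(O)c(OC)c1 | starting material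
2 | methyl 4-hydroxy-3-methoxy-5-(methoxymethoxy)benzoate | COCOc1cc(C(=O)OC)cc(OC)c1O | intermediate
3 | 3,4-dihydroxy-5-methoxybenzaldehyde (5-hydroxyvanillin) | COc1cc(C=O)cc(O)c1O | starting material
4 | 3,4-bis(tert-butyldimethylsilyloxy)-5-methoxybenzaldehyde | COc1cc(C=O)cc(O[Si](C)(C)C(C)(C)C)c1O[Si](C)(C)C(C)(C)C | intermediate
5 | ethyl diazoacetate | CCOC(=O)C=[N+]=[N-] | starting material
6 | ethyl (2S,3R)-3-[3,4-bis(tert-butyldimethylsilyloxy)-5-methoxyphenyl]-3-hydroxy-2-[2-methoxy-4-(methoxycarbonyl)-6-(methoxymethoxy)phenoxy]propanoate | COc1cc([C@@H](O)[C@H](Oc2c(OCOC)cc(C(=O)OC)cc2OC)C(=O)OCC)cc(O[Si](C)(C)C(C)(C)C)c1O[Si](C)(C)C(C)(C)C | intermediate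
7 | ethyl (2S,3R)-3-[3,4-bis(tert-butyldimethylsilyloxy)-5-methoxyphenyl]-3-hydroxy-2-[2-hydroxy-6-methoxy-4-(methoxycarbonyl)phenoxy]propanoate | COc1cc([C@@H](O)[C@H](Oc2c(O)cc(C(=O)OC)cc2OC)C(=O)OCC)cc(O[Si](C)(C)C(C)(C)C)c1O[Si](C)(C)C(C)(C)C | intermediate (formed in step 4, not isolated)
8 | ethyl (2R,3S)-2-[3,4-bis(tert-butyldimethylsilyloxy)-5-methoxyphenyl]-5-methoxy-7-(methoxycarbonyl)-2,3-dihydro-1,4-benzodioxine-3-carboxylate (trans) | COc1cc([C@H]2Oc3cc(C(=O)OC)cc(OC)c3O[C@@H]2C(=O)OCC)cc(O[Si](C)(C)C(C)(C)C)c1O[Si](C)(C)C(C)(C)C | intermediate
9 | [(2R,3R)-2-[3,4-bis(tert-butyldimethylsilyloxy)-5-methoxyphenyl]-5-methoxy-2,3-dihydro-1,4-benzodioxine-3,7-diyl]dimethanol | COc1cc([C@H]2Oc3cc(CO)cc(OC)c3O[C@@H]2CO)cc(O[Si](C)(C)C(C)(C)C)c1O[Si](C)(C)C(C)(C)C | intermediate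
10 | (2R,3R)-2-[3,4-bis(tert-butyldimethylsilyloxy)-5-methoxyphenyl]-3-(hydroxymethyl)-5-methoxy-2,3-dihydro-1,4-benzodioxine-7-carbaldehyde | COc1cc([C@H]2Oc3cc(C=O)cc(OC)c3O[C@@H]2CO)cc(O[Si](C)(C)C(C)(C)C)c1O[Si](C)(C)C(C)(C)C | intermediate
11 | (triphenylphosphoranylidene)acetaldehyde | O=CC=P(c1ccccc1)(c1ccccc1)c1ccccc1 | starting material
12 | (2E)-3-[(2R,3R)-2-[3,4-bis(tert-butyldimethylsilyloxy)-5-methoxyphenyl]-3-(hydroxymethyl)-5-methoxy-2,3-dihydro-1,4-benzodioxin-7-yl]prop-2-enal | COc1cc([C@H]2Oc3cc(/C=C/C=O)cc(OC)c3O[C@@H]2CO)cc(O[Si](C)(C)C(C)(C)C)c1O[Si](C)(C)C(C)(C)C | intermediate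
13 | (2E)-3-[(2R,3R)-2-(3,4-dihydroxy-5-methoxyphenyl)-3-(hydroxymethyl)-5-methoxy-2,3-dihydro-1,4-benzodioxin-7-yl]prop-2-enal | COc1cc([C@H]2Oc3cc(/C=C/C=O)cc(OC)c3O[C@@H]2CO)cc(O)c1O | target

## Step count and least certain steps

Total step count: 8. Longest linear sequence: 7 steps (steps 1, 3, 4, 5, 6, 7, 8; the branch through step 2 is equally long).

Step 3 (key step). The most likely failure is that proton transfer within the oxonium ylide or its enol outruns addition to the electron-rich aldehyde, so that O–H insertion without C–C bond formation dominates. A second risk is low enantiofacial control if the addition takes place away from the phosphate. The fallback uses known chemistry: it sets out from 2, which is O-alkylated with commercial (4S)-4-benzyl-3-(chloroacetyl)-1,3-oxazolidin-2-one (K2CO3, NaI, MeCN, rt) to give the aryloxyacetyl oxazolidinone F1. An Evans syn aldol reaction of F1 (Bu2BOTf, iPr2NEt, CH2Cl2, −78 → 0 °C) with 4 should give the aldol imide F2, the Z boron enolate of the (S)-auxiliary leading to the (2S,3R) adduct. Ethanolysis with EtOMgBr (from EtMgBr and EtOH, THF, 0 °C) removes the auxiliary and comes back to the route at 6.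

Step 1. Alkylation at the other oxygen or at both is the risk, since the selectivity rests only on the different nucleophilicity of the two phenoxides; air oxidation of the dianion is a second hazard. The fallback sets out from 1: benzylation of the more acidic 4-hydroxyl under weak base (BnBr, KHCO3, DMF) gives the benzyl ether F3, MOMCl and iPr2NEt in CH2Cl2 give the fully protected benzoate F4, and hydrogenolysis (H2, Pd/C, EtOAc) comes back at 2.

Step 4. Ionisation next to the ester-bearing carbon may be slow, which would allow loss of the C3 proton from the cation (elimination, which also endangers C3), partial loss of silyl groups, or formation of some cis isomer. A cis isomer must not be corrected with base, because epimerisation at C3 would lead into the enantiomeric trans series. The fallback sets out from 6: NaBH4 (THF–EtOH, 0 °C → rt) reduces only the activated α-aryloxy ester and gives the diol F5. The same acid treatment (TFA, CH2Cl2–(CF3)2CHOH, 0 °C) then closes ring B at a cation that no longer has an ester beside it, to give the hydroxymethyl benzodioxine ester F6. iBu2AlH (CH2Cl2, −78 → 0 °C) reduces the remaining benzoate and comes back at 9.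

Step 7. Addition of the stabilised ylide to the electron-rich aldehyde may be sluggish, and the product enal may undergo a second olefination. The fallback sets out from 10: a Horner–Wadsworth–Emmons reaction with triethyl phosphonoacetate (LiCl, DBU, MeCN) gives the cinnamate ester F7, iBu2AlH (CH2Cl2, −78 °C) gives the allylic alcohol F8, and MnO2 (CH2Cl2, rt) oxidises only the allylic alcohol and comes back at 12.

## Further compounds

F1 | step 3 | methyl 4-{2-[(4S)-4-benzyl-2-oxo-1,3-oxazolidin-3-yl]-2-oxoethoxy}-3-methoxy-5-(methoxymethoxy)benzoate | COCOc1cc(C(=O)OC)cc(OC)c1OCC(=O)N1[C@@H](Cc2ccccc2)COC1=O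
F2 | step 3 | methyl 4-{[(2S,3R)-1-[(4S)-4-benzyl-2-oxo-1,3-oxazolidin-3-yl]-3-[3,4-bis(tert-butyldimethylsilyloxy)-5-methoxyphenyl]-3-hydroxy-1-oxopropan-2-yl]oxy}-3-methoxy-5-(methoxymethoxy)benzoate | COc1cc([C@@H](O)[C@H](Oc2c(OCOC)cc(C(=O)OC)cc2OC)C(=O)N2[C@@H](Cc3ccccc3)COC2=O)cc(O[Si](C)(C)C(C)(C)C)c1O[Si](C)(C)C(C)(C)C
F3 | step 1 | methyl 4-(benzyloxy)-3-hydroxy-5-methoxybenzoate | COC(=O)c1cc(O)c(OCc2ccccc2)c(OC)c1
F4 | step 1 | methyl 4-(benzyloxy)-3-methoxy-5-(methoxymethoxy)benzoate | COCOc1cc(C(=O)OC)cc(OC)c1OCc1ccccc1
F5 | step 4 | methyl 4-{[(1R,2R)-1-[3,4-bis(tert-butyldimethylsilyloxy)-5-methoxyphenyl]-1,3-dihydroxypropan-2-yl]oxy}-3-methoxy-5-(methoxymethoxy)benzoate | COc1cc([C@@H](O)[C@H](Oc2c(OCOC)cc(C(=O)OC)cc2OC)CO)cc(O[Si](C)(C)C(C)(C)C)c1O[Si](C)(C)C(C)(C)C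
F6 | step 4 | methyl (2R,3R)-2-[3,4-bis(tert-butyldimethylsilyloxy)-5-methoxyphenyl]-3-(hydroxymethyl)-5-methoxy-2,3-dihydro-1,4-benzodioxine-7-carboxylate | COc1cc([C@H]2Oc3cc(C(=O)OC)cc(OC)c3O[C@@H]2CO)cc(O[Si](C)(C)C(C)(C)C)c1O[Si](C)(C)C(C)(C)C
F7 | step 7 | ethyl (2E)-3-[(2R,3R)-2-[3,4-bis(tert-butyldimethylsilyloxy)-5-methoxyphenyl]-3-(hydroxymethyl)-5-methoxy-2,3-dihydro-1,4-benzodioxin-7-yl]prop-2-enoate | COc1cc([C@H]2Oc3cc(/C=C/C(=O)OCC)cc(OC)c3O[C@@H]2CO)cc(O[Si](C)(C)C(C)(C)C)c1O[Si](C)(C)C(C)(C)C
F8 | step 7 | (2E)-3-[(2R,3R)-2-[3,4-bis(tert-butyldimethylsilyloxy)-5-methoxyphenyl]-3-(hydroxymethyl)-5-methoxy-2,3-dihydro-1,4-benzodioxin-7-yl]prop-2-en-1-ol | COc1cc([C@H]2Oc3cc(/C=C/CO)cc(OC)c3O[C@@H]2CO)cc(O[Si](C)(C)C(C)(C)C)c1O[Si](C)(C)C(C)(C)C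
A1 | alternative 1 | 3-hydroxy-4-{[(2S)-1-(tert-butyldimethylsilyloxy)-3-[4-hydroxy-3-methoxy-5-(methoxymethoxy)phenyl]propan-2-yl]oxy}-5-methoxybenzaldehyde | COc1cc(C[C@@H](CO[Si](C)(C)C(C)(C)C)Oc2c(O)cc(C=O)cc2OC)cc(OCOC)c1O
A2 | alternative 1 | (2R,3R)-3-[(tert-butyldimethylsilyloxy)methyl]-2-[4-hydroxy-3-methoxy-5-(methoxymethoxy)phenyl]-5-methoxy-2,3-dihydro-1,4-benzodioxine-7-carbaldehyde | COc1cc([C@H]2Oc3cc(C=O)cc(OC)c3O[C@@H]2CO[Si](C)(C)C(C)(C)C)cc(OCOC)c1O
A3 | alternative 2 | methyl 3-methoxy-5-{[3-methoxy-4,5-bis(methoxymethoxy)phenyl]methoxy}-4-(2-oxoethoxy)benzoate | COc1cc(COc2cc(C(=O)OC)cc(OC)c2OCC=O)cc(OCOC)c1OCOC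
A4 | alternative 2 | methyl (2R,3S)-3-formyl-5-methoxy-2-[3-methoxy-4,5-bis(methoxymethoxy)phenyl]-2,3-dihydro-1,4-benzodioxine-7-carboxylate | COc1cc([C@H]2Oc3cc(C(=O)OC)cc(OC)c3O[C@@H]2C=O)cc(OCOC)c1OCOC
A5 | alternative 3 | methyl 4-bromo-3-hydroxy-5-methoxybenzoate | COC(=O)c1cc(O)c(Br)c(OC)c1
A6 | alternative 3 | tert-butyl({(2R,3S)-3-[3-methoxy-4,5-bis(methoxymethoxy)phenyl]oxiran-2-yl}methoxy)diphenylsilane | COc1cc([C@@H]2O[C@@H]2CO[Si](c2ccccc2)(c2ccccc2)C(C)(C)C)cc(OCOC)c1OCOC
A7 | alternative 3 | methyl 4-bromo-3-{[(1R,2R)-3-(tert-butyldiphenylsilyloxy)-2-hydroxy-1-[3-methoxy-4,5-bis(methoxymethoxy)phenyl]propyl]oxy}-5-methoxybenzoate | COc1cc([C@@H](Oc2cc(C(=O)OC)cc(OC)c2Br)[C@H](O)CO[Si](c2ccccc2)(c2ccccc2)C(C)(C)C)cc(OCOC)c1OCOC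
A8 | alternative 3 | methyl (2R,3R)-3-[(tert-butyldiphenylsilyloxy)methyl]-5-methoxy-2-[3-methoxy-4,5-bis(methoxymethoxy)phenyl]-2,3-dihydro-1,4-benzodioxine-7-carboxylate | COc1cc([C@H]2Oc3cc(C(=O)OC)cc(OC)c3O[C@@H]2CO[Si](c2ccccc2)(c2ccccc2)C(C)(C)C)cc(OCOC)c1OCOC
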